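(The data were generated by integration with constants of no real substance.)

A small charge of 0.025 M of solid substrate and a larger one of 0.038 M are the two runs I have for a flask charged with 0.050 M.

| setting | south-west | north-west | flask |
|---|---|---|---|
| solid substrate | 0.025 M | 0.038 M | 0.050 M |
| remark | run made earlier | run made earlier |  |
| time |  |  | 15 d |

- south-west (time / d: side product / %, target / %): 3.00: 40, 7; 6.00: 52, 13; 10.0: 64, 18; 12.0: 66, 20
- north-west (time / d: side product / %, target / %): 1.04: 18, 0; 2.00: 27, 3; 5.00: 46, 16; 12.0: 69, 15

(scatter of a reading: 1.5 percentage points)

- solid substrate is a solid; its amount is given per volume of the solution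
- the numbers in the tables scatter with a standard deviation of 1.5 percentage points
- at the start none of the solid substrate is in solution

- share of side product in side product plus target at 10 h
- share of side product in side product plus target at 15 d
- which of side product and target there is more of at 15 d

I ask first what each given number is worth to the share of side product in side product plus target. Take the charge: at 12.0 d that share reads 76.7 % in the south-west run and 82.1 % in the north-west run. If this gap were a real trend, a straight line through both runs would give 87.1 % for the flask. But the north-west target reads 16 % at 5.00 d and 15 % at 12.0 d, and each reading scatters by 1.5 percentage points, so I do not trust the line. Then take the time: the south-west share falls by 3.3 points from 6.00 d to 12.0 d. At that pace the days up to 15 d are worth 1.6 points, less than the gap between the runs.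

So I pool both runs and commit to 79.4 %: this is the late share, the selectivity toward side product summed over the last readings of both runs. With more side product than target in it, I expect side product to lead at 15 d. At 10 h I expect a share above the 90.0 % read at 2.00 d in the north-west run.

The forecast gives 98 % at 10 h and 80 % at 15 d, within 72 % to 88 %, with side product ahead, noting that “scatter prevents a firm loading trend”. Its late figure lies 0.60 points above mine.

The flask gives 96.3 % at 10 h and 79.1 % at 15 d, with side product at 70.6 % of the charge against 18.6 % for target.

    starting material ⇌ intermediate A (K = 4.50, k = 0.0554 h⁻¹)
    starting material → intermediate B (k = 0.0489 h⁻¹)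
    intermediate B ⇌ intermediate C (K = 2.39, k = 0.0605 h⁻¹)
    intermediate B ⇌ intermediate D (K = 2.60, k = 0.115 h⁻¹)
    intermediate B → side product (k = 0.117 h⁻¹)
    intermediate C → target (k = 0.0272 h⁻¹)
    solid substrate ⇌ starting material, rate k7*(cs7 - [starting material]) while solid is left; crystals form when [starting material] > cs7 (solubility = 45.0 mM, k = 0.0995 h⁻¹)

At 15 d the flask still holds 7.78 % of its charge as intermediate A, yet a tenfold time barely moves the share, which ends at 78.9 %. The late share of 79.4 % lies 0.30 points from the flask's value. Carried to the neighbour flask charged with 0.013 M, it meets a share of 79.1 %.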